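The route rests on opening the pyranone ring C of the 3-substituted flavanone unit at O1–C2. The precursor is then a fully benzylated α-aryl-2'-hydroxychalcone whose α-aryl group is C8'' of an intact (2R)-flavanone. A bifunctional amine–thiourea catalyst adds the ring-A phenol oxygen to C2 (6-endo oxa-Michael), and the resulting C3=C4 enol is protonated anti to the new C2 aryl group. One operation therefore closes ring C, sets C2, and sets C3 in the contra-thermodynamic 2,3-cis sense. The step exploits that C3 is both benzylic and α to the C4 carbonyl, hence planar in the precursor, and that ring A carries a single free ortho hydroxyl.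

Key step: step 9

Remark: unprimed locants refer to the 3-linked flavanone (unit 1), double-primed locants to the 8-linked flavanone (unit 2); the target is read as 2,3-cis (2R,3R) in unit 1 and (2''R) in unit 2, and the sense of induction of the chiral catalyst of step 6 is assumed as stated (otherwise the antipodal ligand is used); the thiourea of step 9 is defined as the pseudoenantiomer that gives the drawn configuration.

Step 1
Reactants: 1 1-[2,4-bis(benzyloxy)-6-hydroxyphenyl]ethan-1-one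
Product: 2 1-[4,6-bis(benzyloxy)-2-hydroxy-3-iodophenyl]ethan-1-one
Conditions: BnMe3N+ ICl2−, NaHCO3, CH2Cl2/MeOH, rt
Reagents that add atoms: benzyltrimethylammonium dichloroiodate, C[N+](C)(C)Cc1ccccc1.Cl[I-]Cl
Why: Electrophilic aromatic iodination, in which the free chelated hydroxyl should direct iodine to its ortho position C3' and not to C5' between the two benzyloxy groups, as known for the dimethyl ether analogue.

Step 2
Reactants: 2 1-[4,6-bis(benzyloxy)-2-hydroxy-3-iodophenyl]ethan-1-one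
Product: 4 5,7-bis(benzyloxy)-8-iodo-4H-chromen-4-one, via enaminone 3 (not isolated)
Conditions: Me2NCH(OMe)2, toluene, 100 °C; then aq HCl, CH2Cl2, 40 °C
Reagents that add atoms: N,N-dimethylformamide dimethyl acetal, COC(OC)N(C)C
Why: Enaminone formation at the methyl ketone followed by acid-promoted addition of the phenol and loss of dimethylamine is the standard chromone synthesis and leaves the aryl iodide and benzyl ethers untouched.

Step 3
Reactants: 1 1-[2,4-bis(benzyloxy)-6-hydroxyphenyl]ethan-1-one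
Product: 5 1-[2,4-bis(benzyloxy)-6-(methoxymethoxy)phenyl]ethan-1-one
Conditions: NaH, MOMCl, DMF, 0 °C to rt
Reagents that add atoms: chloromethyl methyl ether, COCCl
Why: Williamson-type O-alkylation of the sodium phenoxide masks the oxygen that becomes O1, as the only acid-labile group among benzyl ethers, until the key step.

Step 4
Reactants: 5 1-[2,4-bis(benzyloxy)-6-(methoxymethoxy)phenyl]ethan-1-one
Product: 6 ({1-[2,4-bis(benzyloxy)-6-(methoxymethoxy)phenyl]ethenyl}oxy)trimethylsilane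
Conditions: LiN(SiMe3)2, Me3SiCl, THF, −78 °C; non-aqueous work-up, used directly
Reagents that add atoms: chlorotrimethylsilane, C[Si](C)(C)Cl
Why: Deprotonation of the only enolisable position and O-silylation (silyl enol ether formation) give a neutral enolate equivalent for the coupling.

Step 5
Reactants: 4 5,7-bis(benzyloxy)-8-iodo-4H-chromen-4-one; 6 ({1-[2,4-bis(benzyloxy)-6-(methoxymethoxy)phenyl]ethenyl}oxy)trimethylsilane
Product: 7 5,7-bis(benzyloxy)-8-{2-[2,4-bis(benzyloxy)-6-(methoxymethoxy)phenyl]-2-oxoethyl}-4H-chromen-4-one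
Conditions: Pd2(dba)3, P(t-Bu)3, Bu3SnF (mediator, regenerated by CsF), CsF, toluene, 85 °C
Reagents that add atoms: none
Why: Palladium-catalysed α-arylation of a silyl enol ether through the tin enolate formed in situ by fluoride should join C8'' to the future C3 under base-free conditions that spare the chromone, with the bulky phosphine allowing the doubly ortho-substituted aryl iodide to couple.

Step 6
Reactants: 7 5,7-bis(benzyloxy)-8-{2-[2,4-bis(benzyloxy)-6-(methoxymethoxy)phenyl]-2-oxoethyl}-4H-chromen-4-one; 8 [4-(benzyloxy)phenyl]boronic acid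
Product: 9 (2R)-5,7-bis(benzyloxy)-2-[4-(benzyloxy)phenyl]-8-{2-[2,4-bis(benzyloxy)-6-(methoxymethoxy)phenyl]-2-oxoethyl}-2,3-dihydro-4H-chromen-4-one
Conditions: [RhOH(cod)]2 (cat.), (R)-MeO-F12-BIPHEP [(R)-6,6'-dimethoxy-2,2'-bis{bis(3,4,5-trifluorophenyl)phosphino}biphenyl] (cat.), toluene/H2O, 40 °C
Reagents that add atoms: none
Why: Rhodium-catalysed asymmetric 1,4-addition of the arylboronic acid to the chromone (Hayashi–Miyaura reaction), in which the aryl–rhodium species bearing the electron-poor chiral bisphosphine adds to one face of C2'' and so sets C2''(R), the hindered deoxybenzoin ketone and the MOM ether being inert.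

Step 7
Reactants: 9 (2R)-5,7-bis(benzyloxy)-2-[4-(benzyloxy)phenyl]-8-{2-[2,4-bis(benzyloxy)-6-(methoxymethoxy)phenyl]-2-oxoethyl}-2,3-dihydro-4H-chromen-4-one; 10 3,4-bis(benzyloxy)benzaldehyde
Product: 11 (2R)-5,7-bis(benzyloxy)-2-[4-(benzyloxy)phenyl]-8-{(1E)-1-[3,4-bis(benzyloxy)phenyl]-3-[2,4-bis(benzyloxy)-6-(methoxymethoxy)phenyl]-3-oxoprop-1-en-2-yl}-2,3-dihydro-4H-chromen-4-one
Conditions: piperidine (cat.), AcOH (cat.), toluene, 4 Å MS, 80 °C; E isomer purified by chromatography
Reagents that add atoms: none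
Why: Knoevenagel condensation, in which the methylene between the aroyl group and the C8'' aryl ring is far more acidic than C3''-H2 of the flavanone and adds to the piperidine-derived iminium ion of 10, loss of piperidine then giving the more stable E alkene (aryl groups cis, no new stereocentre).

Step 8
Reactants: 11 (2R)-5,7-bis(benzyloxy)-2-[4-(benzyloxy)phenyl]-8-{(1E)-1-[3,4-bis(benzyloxy)phenyl]-3-[2,4-bis(benzyloxy)-6-(methoxymethoxy)phenyl]-3-oxoprop-1-en-2-yl}-2,3-dihydro-4H-chromen-4-one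
Product: 12 (2R)-5,7-bis(benzyloxy)-2-[4-(benzyloxy)phenyl]-8-{(1E)-1-[3,4-bis(benzyloxy)phenyl]-3-[2,4-bis(benzyloxy)-6-hydroxyphenyl]-3-oxoprop-1-en-2-yl}-2,3-dihydro-4H-chromen-4-one
Conditions: HCl (cat.), MeOH/THF, 0 °C to rt; used at once
Reagents that add atoms: none
Why: Acid-catalysed acetal exchange removes the MOM group, which is especially labile ortho to a carbonyl, while the absence of base and the low temperature should keep the hydroxychalcone open and the benzyl ethers intact.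

Step 9
Reactants: 12 (2R)-5,7-bis(benzyloxy)-2-[4-(benzyloxy)phenyl]-8-{(1E)-1-[3,4-bis(benzyloxy)phenyl]-3-[2,4-bis(benzyloxy)-6-hydroxyphenyl]-3-oxoprop-1-en-2-yl}-2,3-dihydro-4H-chromen-4-one
Product: 14 (2R,3R)-5,7-bis(benzyloxy)-2-[3,4-bis(benzyloxy)phenyl]-3-{(2R)-5,7-bis(benzyloxy)-2-[4-(benzyloxy)phenyl]-4-oxo-3,4-dihydro-2H-chromen-8-yl}-2,3-dihydro-4H-chromen-4-one, via C3=C4 enol 13 (not isolated)
Conditions: 9-amino(9-deoxy)epi-quinidine or 9-amino(9-deoxy)epi-quinine 3,5-bis(trifluoromethyl)phenyl thiourea (10 mol %, whichever series gives C2(R) in 14), toluene, −20 °C; cold dilute aq HCl wash at full conversion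
Reagents that add atoms: none
Why: The quinuclidine nitrogen of the catalyst activates the single free ring-A hydroxyl while the thiourea hydrogen-bonds the C4 carbonyl, so that O1 adds to C2 of the enone in an intramolecular oxa-Michael reaction and gives the C3=C4 enol(ate) 13 as an ion pair. The closest known reaction type is the cinchona amine–thiourea-catalysed asymmetric cyclisation of α-substituted 2'-hydroxychalcones to flavanones, run here as a conjugate addition–protonation sequence. Ring C closes in the 6-endo-trig mode. C2 is set by the catalyst, which shields one face of the β-carbon; C3 is set by the substrate, because allylic 1,2-strain with the C3 aryl group forces the new C2 aryl group pseudoaxial and the proton is delivered to the opposite face of the enol, which places the two aryl groups cis. The step needs kinetic control, since the 2,3-trans epimer is the thermodynamic one: the weak base, the non-polar solvent, the low temperature and removal of the catalyst by the acid wash should secure it. Regioselectivity needs no control, because the other ortho oxygen of ring A and O7'' are benzylated.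

Step 10
Reactants: 14 (2R,3R)-5,7-bis(benzyloxy)-2-[3,4-bis(benzyloxy)phenyl]-3-{(2R)-5,7-bis(benzyloxy)-2-[4-(benzyloxy)phenyl]-4-oxo-3,4-dihydro-2H-chromen-8-yl}-2,3-dihydro-4H-chromen-4-one
Product: 15 (2R,3R)-2-(3,4-dihydroxyphenyl)-5,7-dihydroxy-3-[(2R)-5,7-dihydroxy-2-(4-hydroxyphenyl)-4-oxo-3,4-dihydro-2H-chromen-8-yl]-2,3-dihydro-4H-chromen-4-one
Conditions: H2 (1 atm), Pd/C, THF/MeOH, rt
Reagents that add atoms: none
Why: Hydrogenolysis of the seven benzyl ethers under neutral conditions should free all phenols without base or acid, so that the epimerisable C3 and the ring-opening-prone C2 and C2'' keep their configuration.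

Compound list
1 | 1-[2,4-bis(benzyloxy)-6-hydroxyphenyl]ethan-1-one | CC(=O)c1c(O)cc(OCc2ccccc2)cc1OCc1ccccc1 | starting material
2 | 1-[4,6-bis(benzyloxy)-2-hydroxy-3-iodophenyl]ethan-1-one | CC(=O)c1c(O)c(I)c(OCc2ccccc2)cc1OCc1ccccc1 | intermediate
3 | (E)-1-[4,6-bis(benzyloxy)-2-hydroxy-3-iodophenyl]-3-(dimethylamino)prop-2-en-1-one | CN(C)/C=C/C(=O)c1c(O)c(I)c(OCc2ccccc2)cc1OCc1ccccc1 | intermediate
4 | 5,7-bis(benzyloxy)-8-iodo-4H-chromen-4-one | O=c1ccoc2c(I)c(OCc3ccccc3)cc(OCc3ccccc3)c12 | intermediate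
5 | 1-[2,4-bis(benzyloxy)-6-(methoxymethoxy)phenyl]ethan-1-one | CC(=O)c1c(OCOC)cc(OCc2ccccc2)cc1OCc1ccccc1 | intermediate
6 | ({1-[2,4-bis(benzyloxy)-6-(methoxymethoxy)phenyl]ethenyl}oxy)trimethylsilane | C=C(O[Si](C)(C)C)c1c(OCOC)cc(OCc2ccccc2)cc1OCc1ccccc1 | intermediate
7 | 5,7-bis(benzyloxy)-8-{2-[2,4-bis(benzyloxy)-6-(methoxymethoxy)phenyl]-2-oxoethyl}-4H-chromen-4-one | O=c1ccoc2c(CC(=O)c3c(OCOC)cc(OCc4ccccc4)cc3OCc3ccccc3)c(OCc3ccccc3)cc(OCc3ccccc3)c12 | intermediate
8 | [4-(benzyloxy)phenyl]boronic acid | OB(O)c1ccc(OCc2ccccc2)cc1 | starting material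
9 | (2R)-5,7-bis(benzyloxy)-2-[4-(benzyloxy)phenyl]-8-{2-[2,4-bis(benzyloxy)-6-(methoxymethoxy)phenyl]-2-oxoethyl}-2,3-dihydro-4H-chromen-4-one | O=C1C[C@H](c2ccc(OCc3ccccc3)cc2)Oc2c1c(OCc1ccccc1)cc(OCc1ccccc1)c2CC(=O)c1c(OCOC)cc(OCc2ccccc2)cc1OCc1ccccc1 | intermediate
10 | 3,4-bis(benzyloxy)benzaldehyde | O=Cc1ccc(OCc2ccccc2)c(OCc2ccccc2)c1 | starting material
11 | (2R)-5,7-bis(benzyloxy)-2-[4-(benzyloxy)phenyl]-8-{(1E)-1-[3,4-bis(benzyloxy)phenyl]-3-[2,4-bis(benzyloxy)-6-(methoxymethoxy)phenyl]-3-oxoprop-1-en-2-yl}-2,3-dihydro-4H-chromen-4-one | O=C1C[C@H](c2ccc(OCc3ccccc3)cc2)Oc2c1c(OCc1ccccc1)cc(OCc1ccccc1)c2/C(=C\c1ccc(OCc2ccccc2)c(OCc2ccccc2)c1)C(=O)c1c(OCOC)cc(OCc2ccccc2)cc1OCc1ccccc1 | intermediate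
12 | (2R)-5,7-bis(benzyloxy)-2-[4-(benzyloxy)phenyl]-8-{(1E)-1-[3,4-bis(benzyloxy)phenyl]-3-[2,4-bis(benzyloxy)-6-hydroxyphenyl]-3-oxoprop-1-en-2-yl}-2,3-dihydro-4H-chromen-4-one | O=C1C[C@H](c2ccc(OCc3ccccc3)cc2)Oc2c1c(OCc1ccccc1)cc(OCc1ccccc1)c2/C(=C\c1ccc(OCc2ccccc2)c(OCc2ccccc2)c1)C(=O)c1c(O)cc(OCc2ccccc2)cc1OCc1ccccc1 | intermediate
13 | (2R)-5,7-bis(benzyloxy)-2-[4-(benzyloxy)phenyl]-8-{(2S)-5,7-bis(benzyloxy)-2-[3,4-bis(benzyloxy)phenyl]-4-hydroxy-2H-chromen-3-yl}-2,3-dihydro-4H-chromen-4-one (enol; the 2S descriptor is a priority change only, the arrangement at C2 is that of 14) | O=C1C[C@H](c2ccc(OCc3ccccc3)cc2)Oc2c1c(OCc1ccccc1)cc(OCc1ccccc1)c2C1=C(O)c2c(OCc3ccccc3)cc(OCc3ccccc3)cc2O[C@H]1c1ccc(OCc2ccccc2)c(OCc2ccccc2)c1 | intermediate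
14 | (2R,3R)-5,7-bis(benzyloxy)-2-[3,4-bis(benzyloxy)phenyl]-3-{(2R)-5,7-bis(benzyloxy)-2-[4-(benzyloxy)phenyl]-4-oxo-3,4-dihydro-2H-chromen-8-yl}-2,3-dihydro-4H-chromen-4-one (2,3-cis) | O=C1C[C@H](c2ccc(OCc3ccccc3)cc2)Oc2c1c(OCc1ccccc1)cc(OCc1ccccc1)c2[C@H]1C(=O)c2c(OCc3ccccc3)cc(OCc3ccccc3)cc2O[C@H]1c1ccc(OCc2ccccc2)c(OCc2ccccc2)c1 | intermediate
15 | (2R,3R)-2-(3,4-dihydroxyphenyl)-5,7-dihydroxy-3-[(2R)-5,7-dihydroxy-2-(4-hydroxyphenyl)-4-oxo-3,4-dihydro-2H-chromen-8-yl]-2,3-dihydro-4H-chromen-4-one (2,3-cis) | O=C1C[C@H](c2ccc(O)cc2)Oc2c1c(O)cc(O)c2[C@H]1C(=O)c2c(O)cc(O)cc2O[C@H]1c1ccc(O)c(O)c1 | target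

Total step count: 10.
Longest linear sequence: 8 steps (steps 3, 4, 5, 6, 7, 8, 9, 10 from compound 1; the branch through steps 1 and 2 is equally long).

Steps most likely to fail

Step 9. The kinetic 2,3-cis product may equilibrate to the trans epimer through enolisation at C3 under the amine catalyst, the catalyst may discriminate the faces of C2 poorly, or ring closure may already begin without control during step 8. The fallback sets out from 12 and comes back to the route at 14. Compound 12 is irradiated at 365 nm in degassed benzene/acetonitrile without base. Excited-state proton transfer from the 2'-hydroxyl to the C4 carbonyl and thermal oxa-6π ring closure of the resulting o-quinonoid dienol should give enol 13 and its C2 epimer, the (2R)-configured enol F1, without facial preference. Both should ketonise under the same substrate control to the cis ketones, 14 and the (2S,3S) diastereomer F2. These differ in their relation to C2''(R) and are separated by chromatography.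

Step 5. Transmetalation and reductive elimination may be slow at the doubly ortho-substituted aryl–palladium centre, so that protodesilylation of 6 back to 5 and hydrodeiodination of 4 take over. The fallback reverses the polarity of the coupling; it sets out from 4 and 6 and comes back at 7. Miyaura borylation of 4 (B2pin2, PdCl2(dppf), KOAc, dioxane, 80 °C) should give the pinacol boronate F3. Bromination of 6 with N-bromosuccinimide (THF, 0 °C) should give the α-bromoketone F4. Suzuki–Miyaura coupling of F3 with F4 (Pd(OAc)2, SPhos, K3PO4, toluene/H2O, 60 °C) then forms the C8''–CH2 bond of 7.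

Step 7. Condensation at the doubly hindered methylene may be sluggish, leaving time for amine-induced opening of the flavanone ring (erosion of C2'') or for loss of the MOM group followed by uncontrolled ring closure. The fallback replaces the condensation by a directed aldol addition and a separate elimination; it sets out from 9 and comes back at 11. The boron enolate of 9 (Bu2BOTf, i-Pr2NEt, CH2Cl2, −78 °C) is treated with 10 to give the β-hydroxy ketone F5 as a mixture of diastereomers. Mesylation (MsCl, Et3N, CH2Cl2, 0 °C) gives the mesylate F6, and elimination with DBU at 0 °C gives 11.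

Further compounds
F1 | step 9 | (2R)-5,7-bis(benzyloxy)-2-[4-(benzyloxy)phenyl]-8-{(2R)-5,7-bis(benzyloxy)-2-[3,4-bis(benzyloxy)phenyl]-4-hydroxy-2H-chromen-3-yl}-2,3-dihydro-4H-chromen-4-one (C2 epimer of enol 13) | O=C1C[C@H](c2ccc(OCc3ccccc3)cc2)Oc2c1c(OCc1ccccc1)cc(OCc1ccccc1)c2C1=C(O)c2c(OCc3ccccc3)cc(OCc3ccccc3)cc2O[C@@H]1c1ccc(OCc2ccccc2)c(OCc2ccccc2)c1
F2 | step 9 | (2S,3S)-5,7-bis(benzyloxy)-2-[3,4-bis(benzyloxy)phenyl]-3-{(2R)-5,7-bis(benzyloxy)-2-[4-(benzyloxy)phenyl]-4-oxo-3,4-dihydro-2H-chromen-8-yl}-2,3-dihydro-4H-chromen-4-one | O=C1C[C@H](c2ccc(OCc3ccccc3)cc2)Oc2c1c(OCc1ccccc1)cc(OCc1ccccc1)c2[C@@H]1C(=O)c2c(OCc3ccccc3)cc(OCc3ccccc3)cc2O[C@@H]1c1ccc(OCc2ccccc2)c(OCc2ccccc2)c1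
F3 | step 5 | 5,7-bis(benzyloxy)-8-(4,4,5,5-tetramethyl-1,3,2-dioxaborolan-2-yl)-4H-chromen-4-one | CC1(C)OB(OC1(C)C)c1c(OCc2ccccc2)cc(OCc2ccccc2)c2c(=O)ccoc12
F4 | step 5 | 2-bromo-1-[2,4-bis(benzyloxy)-6-(methoxymethoxy)phenyl]ethan-1-one | BrCC(=O)c1c(OCOC)cc(OCc2ccccc2)cc1OCc1ccccc1
F5 | step 7 | (2R)-5,7-bis(benzyloxy)-2-[4-(benzyloxy)phenyl]-8-{1-[3,4-bis(benzyloxy)phenyl]-3-[2,4-bis(benzyloxy)-6-(methoxymethoxy)phenyl]-1-hydroxy-3-oxopropan-2-yl}-2,3-dihydro-4H-chromen-4-one (mixture of diastereomers at the two new centres) | O=C1C[C@H](c2ccc(OCc3ccccc3)cc2)Oc2c1c(OCc1ccccc1)cc(OCc1ccccc1)c2C(C(O)c1ccc(OCc2ccccc2)c(OCc2ccccc2)c1)C(=O)c1c(OCOC)cc(OCc2ccccc2)cc1OCc1ccccc1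
F6 | step 7 | 1-[3,4-bis(benzyloxy)phenyl]-2-{(2R)-5,7-bis(benzyloxy)-2-[4-(benzyloxy)phenyl]-4-oxo-3,4-dihydro-2H-chromen-8-yl}-3-[2,4-bis(benzyloxy)-6-(methoxymethoxy)phenyl]-3-oxopropyl methanesulfonate (mixture of diastereomers at the two new centres) | O=C1C[C@H](c2ccc(OCc3ccccc3)cc2)Oc2c1c(OCc1ccccc1)cc(OCc1ccccc1)c2C(C(OS(C)(=O)=O)c1ccc(OCc2ccccc2)c(OCc2ccccc2)c1)C(=O)c1c(OCOC)cc(OCc2ccccc2)cc1OCc1ccccc1
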